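The readings were computed for substances that don't exist; scatter was added.

I began with an easy sum: the last three readings of theta add up to 101%, so within the scatter these three forms account for the charge.

| setting | eta | theta | spring | dawn | summer |
|---|---|---|---|---|---|
| starting complex | 35 mM (fed, over 40 s) | 35 mM (fed, over 40 s) | 35 mM (fed, over 40 s) | 35 mM (fed, over 40 s) | 35 mM (fed, over 40 s) |
| incoming ligand | 25 mM | 110 mM | 52.5 mM | 140 mM | 28.0 mM |
| remark | run made earlier | run made earlier |  |  |  |
| time |  |  | 2.0 min | 2.0 min | 2.0 min |

| run | time / s | complex with one exchanged / % | complex with two exchanged / % | starting complex / % |
|---|---|---|---|---|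
| eta | 10.0 | 1.6 | 0.4 | 23.4 |
| eta | 30.0 | 9.6 | 1.5 | 64.0 |
| eta | 50.0 | 16.7 | 6.5 | 76.9 |
| eta | 80.0 | 22.6 | 9.0 | 69.1 |
| theta | 20.0 | 9.5 | 10.5 | 30.8 |
| theta | 40.0 | 24.8 | 26.5 | 50.2 |
| theta | 60.0 | 32.7 | 36.4 | 33.5 |
| theta | 80.0 | 35.0 | 38.9 | 27.5 |

(each reading ± 1 percentage point)

- percentages count the whole charge, also what has not yet gone in

- which of these holds the largest part of the starting complex at the end of spring (starting complex / complex with two exchanged / complex with one exchanged)
- which of these holds the largest part of the starting complex at the end of dawn (starting complex / complex with two exchanged / complex with one exchanged)
- which of these holds the largest part of the starting complex at the end of summer (starting complex / complex with two exchanged / complex with one exchanged)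
- amount of complex with one exchanged at the end of spring, in percent of the starting complex charged

From that last theta reading I formed the spread 1.15, the square of the one-exchanged share over the starting share times the two-exchanged share. Chance over two like sites makes it 4, the zero of the scale, so theta's reading stood well below chance.

Next I counted one leaving ligand per exchange. Theta then held 39.5 mM of leaving ligand against 70.5 mM of incoming ligand not taken up, a ratio of 0.560. That turned the shares into two apparent exchange constants, 0.713 and 0.622.

I assumed spring would be at rest at its end, under thermodynamic control, since it runs twice as long after the feed as theta's last reading. I tried an uptake of 26.2 mM, which is 0.750 equiv, so that leaving ligand and the incoming ligand not taken up stood equal in my reckoning. With that ratio of one, the starting, one-exchanged and two-exchanged shares came out at 46.4%, 33.1% and 20.6%. Their uptake of 0.742 equiv returned nearly what I had assumed.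

The weak link was the spread itself: theta's reading at 60.0 s gave 0.877, and the last reading stood higher than that, so it seemed still to be climbing. So I let it climb as much again, to 1.41, holding the product of the constants. Spring's one-exchanged share became 35.4%, and I committed to the middle, 34.2%.

The forecast named starting complex for spring, complex with two exchanged for dawn, starting complex for summer, and 33% of complex with one exchanged in spring, on a stepwise exchange of which it said “which points to reversibility”.

Spring ended with 34.1% of complex with one exchanged, and the largest parts were starting complex in spring, complex with two exchanged in dawn and starting complex in summer.

    complex with one exchanged + incoming ligand ⇌ leaving ligand + complex with two exchanged (K = 1.60, k = 2.80 /M/s)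
    starting complex + incoming ligand ⇌ leaving ligand + complex with one exchanged (K = 2.10, k = 1.40 /M/s)
    incoming ligand ⇌ dormant form (K = 1.70, k = 0.340 /s)

Spread by chance over two like sites, spring's uptake of 0.747 equiv would have put 46.8% in complex with one exchanged, more than the flask held. Carrying my spread of 1.15 to dawn, with its ends of 20.3% starting complex and 45.1% complex with two exchanged, gives 32.4% of complex with one exchanged, and dawn held 34.6%.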